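**Plan**
Locants: ring = furan-2(5H)-one O1, C2(=O), C3(CH3), C4(OH), C5; side chain C1'–C13' (3'E,5'E-diene; methyls on C2', C6', C10'; furan-3-yl on C13').
Retrosynthetic cuts, in order: C4'–C5' (Suzuki coupling); C3'=C4' (cross-metathesis); ring C2–C3 together with C4–C5 (one pot, back to an open-chain O-alkyl carbamate plus a propanoyl unit); C2'–CH3 (allylic substitution); on the left half C6'–CH3 (carboalumination), C6'–C7' (acetylide alkylation), C12'–C13' (furylmethyl coupling to citronellyl bromide).
Forward: the only ring to be made, the tetronic acid, is closed early on a five-carbon carbamate; the chain is then joined by metathesis and Suzuki coupling to a left half grown from (R)-citronellyl bromide.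
Enabling feature: O1–C2(=O) is a carbonic-acid-level carbon already bonded to the C5 oxygen, so an N,N-diisopropylcarbamate on the future C5–O both reverses the polarity of C5 (it becomes a carbanion that takes C4 as an acyl cation) and serves as the internal acyl donor that C3 attacks.
Stereochemistry: C5 from (−)-sparteine-controlled deprotonation and retentive acylation; C2' from Cu/TaniaPhos allylic methylation; C10' from (R)-citronellyl bromide; 3'E from metathesis, 5'E from syn-carboalumination, both retained in the Suzuki step.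
Key step: step 4

Remark: the sense of induction of (R,R)-TaniaPhos on this aliphatic allyl bromide is assumed to parallel that known for cinnamyl bromide; the antipodal ligand would be used if the first run shows the opposite sense.

**Step 1**
Reactants: 1 but-3-en-1-ol; 2 N,N-di(propan-2-yl)carbamoyl chloride
Product: 3 but-3-en-1-yl N,N-di(propan-2-yl)carbamate
Conditions: Et3N, CH2Cl2, reflux
Reagents that add atoms: none
Why: O-carbamoylation of a primary alcohol with a carbamoyl chloride is the standard preparation of Hoppe carbamates, and no stereocentre is involved.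

**Step 2**
Reactants: 3 but-3-en-1-yl N,N-di(propan-2-yl)carbamate; 4 (2E)-1,4-dibromobut-2-ene
Product: 5 (3E)-5-bromopent-3-en-1-yl N,N-di(propan-2-yl)carbamate
Conditions: 4 (3 equiv), second-generation Hoveyda–Grubbs catalyst [(H2IMes)Cl2Ru=CH(C6H4-2-OiPr)] (2 mol%), CH2Cl2, 40 °C
Reagents that add atoms: none
Why: olefin cross-metathesis of a terminal alkene with excess symmetrical 1,4-dibromobut-2-ene is an established route to (E)-allyl bromides (E favoured thermodynamically), and the carbamate is inert to the ruthenium carbene.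

**Step 3**
Reactants: 5 (3E)-5-bromopent-3-en-1-yl N,N-di(propan-2-yl)carbamate
Product: 6 (3R)-3-methylpent-4-en-1-yl N,N-di(propan-2-yl)carbamate
Conditions: MeMgBr, CuBr·SMe2 (1 mol%), (R,R)-TaniaPhos (1.2 mol%), CH2Cl2, −78 °C
Reagents that add atoms: methylmagnesium bromide, C[Mg]Br
Why: copper-catalysed asymmetric allylic alkylation (SN2' attack of the methyl Grignard reagent) is known to give branched 3-methyl-1-alkenes from functionalised aliphatic (E)-allyl bromides; the ligand fixes the face of γ-attack and so sets the (R) centre, and the hindered carbamate does not react with MeMgBr at −78 °C.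

**Step 4**
Reactants: 6 (3R)-3-methylpent-4-en-1-yl N,N-di(propan-2-yl)carbamate
Product: 10 (5R)-4-hydroxy-3-methyl-5-[(2R)-2-methylbut-3-en-1-yl]furan-2(5H)-one, via lithiated carbamate 7 (not isolated), via carbamoyloxy ketone 8 (not isolated), via hydroxy keto amide 9 (not isolated)
Conditions: (i) s-BuLi, (−)-sparteine, Et2O, −78 °C, 5 h; (ii) EtCOCl, −78 °C; (iii) LiN(SiMe3)2, THF, −78 → 0 °C; (iv) CF3CO2H, PhMe, 60 °C (one pot)
Reagents that add atoms: propanoyl chloride, CCC(=O)Cl; s-butyllithium, [Li]C(C)CC (its lithium is carried only in intermediate 7)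
Why: Proposed new method: s-BuLi/(−)-sparteine removes the pro-S hydrogen on the carbon bearing the carbamate oxygen (Hoppe deprotonation) to give the configurationally stable, chelated (S)-α-oxy organolithium 7, a polarity-reversed C5 that is acylated with retention by propanoyl chloride to give ketone 8 (C4–C5 bond). LiN(SiMe3)2 then enolises the ethyl side, the enolate carbon C3 attacks the carbamate carbonyl C2 (C2–C3 bond) and the tetrahedral adduct opens to the β-keto amide 9 (1,4-O→C carbamoyl shift, driven by formation of the doubly stabilised enolate; any transfer to the enolate oxygen is reversible and drains into this sink), after which CF3CO2H lets the C5 hydroxyl displace diisopropylamine to give the tetronic acid. The closest known reaction types are the acylation of sparteine-complexed lithiated carbamates with acid chlorides and the carbamoyl Baker–Venkataraman shift of aryl carbamates with acid lactonisation to 4-hydroxycoumarins; that shift has not been shown on an aliphatic α-carbamoyloxy ketone or run as a cascade from the lithiated carbamate. Ring closure: the C-acyl transfer passes through a five-membered adduct formed by 5-(enolendo)-exo-trig attack, the mode of Lacey–Dieckmann tetronic acid closures, and the lactone O1–C2 bond is re-made by 5-exo-trig attack of the hydroxyl on the amide. The only new stereocentre, C5, is fixed by the chiral diamine (reagent control over the remote C-methyl centre) and is carried through with retention. The step needs enolisation of 8 away from C5, which the kinetic base at −78 °C and the steric shielding of C5–H by the diisopropylcarbamoyloxy group should secure, and C5 is no longer acidic once the β-keto amide enolate has formed.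

**Step 5**
Reactants: 10 (5R)-4-hydroxy-3-methyl-5-[(2R)-2-methylbut-3-en-1-yl]furan-2(5H)-one; 11 2-ethenyl-4,4,5,5-tetramethyl-1,3,2-dioxaborolane
Product: 12 (5R)-4-hydroxy-3-methyl-5-[(2R,3E)-2-methyl-4-(4,4,5,5-tetramethyl-1,3,2-dioxaborolan-2-yl)but-3-en-1-yl]furan-2(5H)-one
Conditions: 11 (2 equiv), second-generation Grubbs catalyst [(H2IMes)(PCy3)Cl2Ru=CHPh] (5 mol%), CH2Cl2, 40 °C
Reagents that add atoms: none
Why: ruthenium-catalysed cross-metathesis of a terminal alkene with vinyl pinacol boronate is known to give (E)-alkenylboronates (the bulky boryl group enforces E), the catalyst tolerates acidic OH groups, and neither stereocentre is touched.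

**Step 6**
Reactants: 13 (6R)-8-bromo-2,6-dimethyloct-2-ene ((R)-citronellyl bromide); 14 3-(bromomethyl)furan
Product: 16 3-[(4S)-4,8-dimethylnon-7-en-1-yl]furan, via citronellylmagnesium bromide 15 (not isolated)
Conditions: Mg, THF; then 14, Li2CuCl4 (3 mol%), THF, −20 → 0 °C
Reagents that add atoms: magnesium, [Mg] (carried only in intermediate 15)
Why: copper-catalysed (Kochi-type) sp3–sp3 coupling of a primary alkyl Grignard reagent with a reactive furylmethyl bromide; the chiral-pool stereocentre is remote and unaffected (its descriptor changes only through ligand priorities).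

**Step 7**
Reactants: 16 3-[(4S)-4,8-dimethylnon-7-en-1-yl]furan
Product: 17 (4S)-7-(furan-3-yl)-4-methylheptanal
Conditions: OsO4 (2 mol%), NaIO4, 2,6-lutidine, dioxane/H2O, rt
Reagents that add atoms: sodium periodate, [Na+].[O-]I(=O)(=O)=O (oxygen source, relayed through catalytic osmium tetroxide, O=[Os](=O)(=O)=O)
Why: Lemieux–Johnson cleavage (catalytic dihydroxylation, then periodate glycol fission) attacks the electron-rich trisubstituted alkene, whereas an aromatic furan ring is known to survive catalytic OsO4 dihydroxylation of vinylfurans, and 2,6-lutidine suppresses over-oxidation.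

**Step 8**
Reactants: 17 (4S)-7-(furan-3-yl)-4-methylheptanal
Product: 18 (4S)-7-(furan-3-yl)-4-methylheptan-1-ol
Conditions: NaBH4, MeOH, 0 °C
Reagents that add atoms: none
Why: chemoselective borohydride reduction of an aldehyde; nothing else in the molecule is reducible.

**Step 9**
Reactants: 18 (4S)-7-(furan-3-yl)-4-methylheptan-1-ol
Product: 19 3-[(4S)-7-iodo-4-methylheptyl]furan
Conditions: I2, PPh3, imidazole, CH2Cl2, 0 °C → rt
Reagents that add atoms: iodine, II
Why: Appel-type (Garegg–Samuelsson) iodination of a primary alcohol under buffered, essentially neutral conditions that the furan tolerates.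

**Step 10**
Reactants: 19 3-[(4S)-7-iodo-4-methylheptyl]furan
Product: 20 3-[(4R)-4-methylnon-8-yn-1-yl]furan
Conditions: LiC≡CH·H2NCH2CH2NH2, DMSO, rt
Reagents that add atoms: lithium acetylide–ethylenediamine complex, [Li]C#C.NCCN
Why: SN2 alkylation of lithium acetylide by a primary iodide in DMSO is a standard two-carbon homologation to a terminal alkyne (the descriptor changes only through ligand priorities).

**Step 11**
Reactants: 20 3-[(4R)-4-methylnon-8-yn-1-yl]furan
Product: 22 3-[(4S,8E)-9-iodo-4,8-dimethylnon-8-en-1-yl]furan, via alkenyldimethylalane 21 (not isolated)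
Conditions: Me3Al, Cp2ZrCl2 (0.25 equiv), CH2Cl2, 0 °C → rt; then I2, THF, −30 → 0 °C
Reagents that add atoms: trimethylaluminium, C[Al](C)C; iodine, II
Why: Negishi zirconium-catalysed carboalumination adds CH3 and Al syn across the terminal alkyne with methyl on the internal carbon, and iodinolysis of the alkenylalane proceeds with retention, so the (E)-2-methyl-1-iodoalkene should form as a single isomer.

**Step 12**
Reactants: 12 (5R)-4-hydroxy-3-methyl-5-[(2R,3E)-2-methyl-4-(4,4,5,5-tetramethyl-1,3,2-dioxaborolan-2-yl)but-3-en-1-yl]furan-2(5H)-one; 22 3-[(4S,8E)-9-iodo-4,8-dimethylnon-8-en-1-yl]furan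
Product: 23 (5R)-5-[(2R,3E,5E,10R)-13-(furan-3-yl)-2,6,10-trimethyltrideca-3,5-dien-1-yl]-4-hydroxy-3-methylfuran-2(5H)-one (target)
Conditions: Pd(dppf)Cl2 (5 mol%), K3PO4 (aq.), THF, 45 °C, degassed; then aq. NaH2PO4 to pH 3
Reagents that add atoms: none
Why: Suzuki–Miyaura coupling of an (E)-alkenylboronate with an (E)-alkenyl iodide proceeds with retention at both sp2 carbons and so fixes the (3E,5E)-diene; the tetronic acid is present as its potassium salt, is set free on acidification, and the three stereocentres are not involved.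

**Compound list**
1 | but-3-en-1-ol | C=CCCO | starting material
2 | N,N-di(propan-2-yl)carbamoyl chloride | CC(C)N(C(C)C)C(=O)Cl | starting material
3 | but-3-en-1-yl N,N-di(propan-2-yl)carbamate | C=CCCOC(=O)N(C(C)C)C(C)C | intermediate
4 | (2E)-1,4-dibromobut-2-ene | BrC/C=C/CBr | starting material
5 | (3E)-5-bromopent-3-en-1-yl N,N-di(propan-2-yl)carbamate | BrC/C=C/CCOC(=O)N(C(C)C)C(C)C | intermediate
6 | (3R)-3-methylpent-4-en-1-yl N,N-di(propan-2-yl)carbamate | C=C[C@H](C)CCOC(=O)N(C(C)C)C(C)C | intermediate
7 | (1S,3R)-1-lithio-3-methylpent-4-en-1-yl N,N-di(propan-2-yl)carbamate (as its (−)-sparteine complex; formed in the flask) | [Li][C@@H](C[C@@H](C)C=C)OC(=O)N(C(C)C)C(C)C | intermediate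
8 | (4R,6R)-6-methyl-3-oxooct-7-en-4-yl N,N-di(propan-2-yl)carbamate (formed in the flask) | CCC(=O)[C@@H](C[C@@H](C)C=C)OC(=O)N(C(C)C)C(C)C | intermediate
9 | (4R,6R)-4-hydroxy-2,6-dimethyl-3-oxo-N,N-di(propan-2-yl)oct-7-enamide (C2 epimers; formed in the flask) | CC(C(=O)N(C(C)C)C(C)C)C(=O)[C@H](O)C[C@@H](C)C=C | intermediate
10 | (5R)-4-hydroxy-3-methyl-5-[(2R)-2-methylbut-3-en-1-yl]furan-2(5H)-one | CC1=C(O)[C@@H](C[C@@H](C)C=C)OC1=O | intermediate
11 | 2-ethenyl-4,4,5,5-tetramethyl-1,3,2-dioxaborolane | C=CB1OC(C)(C)C(C)(C)O1 | starting material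
12 | (5R)-4-hydroxy-3-methyl-5-[(2R,3E)-2-methyl-4-(4,4,5,5-tetramethyl-1,3,2-dioxaborolan-2-yl)but-3-en-1-yl]furan-2(5H)-one | CC1=C(O)[C@@H](C[C@@H](C)/C=C/B2OC(C)(C)C(C)(C)O2)OC1=O | intermediate
13 | (6R)-8-bromo-2,6-dimethyloct-2-ene ((R)-citronellyl bromide) | CC(C)=CCC[C@@H](C)CCBr | starting material
14 | 3-(bromomethyl)furan | BrCc1ccoc1 | starting material
15 | [(3R)-3,7-dimethyloct-6-en-1-yl]magnesium bromide (formed in the flask) | CC(C)=CCC[C@@H](C)CC[Mg]Br | intermediate
16 | 3-[(4S)-4,8-dimethylnon-7-en-1-yl]furan | CC(C)=CCC[C@@H](C)CCCc1ccoc1 | intermediate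
17 | (4S)-7-(furan-3-yl)-4-methylheptanal | O=CCC[C@@H](C)CCCc1ccoc1 | intermediate
18 | (4S)-7-(furan-3-yl)-4-methylheptan-1-ol | OCCC[C@@H](C)CCCc1ccoc1 | intermediate
19 | 3-[(4S)-7-iodo-4-methylheptyl]furan | ICCC[C@@H](C)CCCc1ccoc1 | intermediate
20 | 3-[(4R)-4-methylnon-8-yn-1-yl]furan | C#CCCC[C@@H](C)CCCc1ccoc1 | intermediate
21 | [(1E,6S)-9-(furan-3-yl)-2,6-dimethylnon-1-en-1-yl]dimethylalumane (formed in the flask) | C[Al](C)/C=C(\C)CCC[C@@H](C)CCCc1ccoc1 | intermediate
22 | 3-[(4S,8E)-9-iodo-4,8-dimethylnon-8-en-1-yl]furan | I/C=C(\C)CCC[C@@H](C)CCCc1ccoc1 | intermediate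
23 | (5R)-5-[(2R,3E,5E,10R)-13-(furan-3-yl)-2,6,10-trimethyltrideca-3,5-dien-1-yl]-4-hydroxy-3-methylfuran-2(5H)-one | CC1=C(O)[C@@H](C[C@@H](C)/C=C/C=C(\C)CCC[C@@H](C)CCCc2ccoc2)OC1=O | target

**Step count and risks**
Total step count: 12. Longest linear sequence: 7 (steps 6–12).

Steps most likely to fail:

1. Step 4 (the labelled step). What may go wrong: enolisation of ketone 8 toward C5 with loss of configuration, transfer of the carbamoyl group to the enolate oxygen instead of carbon, or incomplete amide-to-lactone closure. Fallback with known chemistry only, from 6 back to 10: LiAlH4 (THF, reflux) cleaves the carbamate to (3R)-3-methylpent-4-en-1-ol F1. Swern oxidation gives (3R)-3-methylpent-4-enal F2. HCN addition catalysed by (R)-hydroxynitrile lyase from almond gives (2R,4R)-2-hydroxy-4-methylhex-5-enenitrile F3. Pinner methanolysis (HCl, MeOH; then H2O) gives methyl (2R,4R)-2-hydroxy-4-methylhex-5-enoate F4. Propanoyl chloride/pyridine gives methyl (2R,4R)-4-methyl-2-(propanoyloxy)hex-5-enoate F5. Dieckmann cyclisation (LiN(SiMe3)2, THF, −78 °C → rt, acid work-up) then closes ring bond C3–C4 and gives 10; C5 now comes from the enzymatic cyanohydrin.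

2. Step 5. What may go wrong: deactivation of the ruthenium carbene by the free acidic enol and its chelating conjugate base, and loss of the polar boronate on purification. Fallback, from 10 to 23, carries the tetronic acid masked through all metal-catalysed steps. Me2SO4/K2CO3 in acetone gives (5R)-4-methoxy-3-methyl-5-[(2R)-2-methylbut-3-en-1-yl]furan-2(5H)-one F6. Cross-metathesis with 11 gives (5R)-4-methoxy-3-methyl-5-[(2R,3E)-2-methyl-4-(4,4,5,5-tetramethyl-1,3,2-dioxaborolan-2-yl)but-3-en-1-yl]furan-2(5H)-one F7. Suzuki coupling with 22 gives (5R)-5-[(2R,3E,5E,10R)-13-(furan-3-yl)-2,6,10-trimethyltrideca-3,5-dien-1-yl]-4-methoxy-3-methylfuran-2(5H)-one F8. SN2 demethylation with LiCl in DMSO at 60 °C returns the route at 23.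

3. Step 7. What may go wrong: competing oxidation of the furan ring during the osmium/periodate cleavage. Fallback, from 13 to 18, moves the oxidation ahead of furan installation. Ozonolysis of 13 (CH2Cl2/MeOH, −78 °C) with NaBH4 work-up gives (4R)-6-bromo-4-methylhexan-1-ol F9. TBSCl/imidazole gives {[(4R)-6-bromo-4-methylhexyl]oxy}(tert-butyl)dimethylsilane F10. Mg in THF gives {(3R)-6-[(tert-butyldimethylsilyl)oxy]-3-methylhexyl}magnesium bromide F11, which is coupled with 14 under Li2CuCl4 catalysis to give tert-butyl{[(4S)-7-(furan-3-yl)-4-methylheptyl]oxy}dimethylsilane F12. Bu4NF in THF returns the route at 18.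

**Further compounds**
F1 | step 4 | (3R)-3-methylpent-4-en-1-ol | OCC[C@@H](C)C=C
F2 | step 4 | (3R)-3-methylpent-4-enal | O=CC[C@@H](C)C=C
F3 | step 4 | (2R,4R)-2-hydroxy-4-methylhex-5-enenitrile | N#C[C@H](O)C[C@@H](C)C=C
F4 | step 4 | methyl (2R,4R)-2-hydroxy-4-methylhex-5-enoate | COC(=O)[C@H](O)C[C@@H](C)C=C
F5 | step 4 | methyl (2R,4R)-4-methyl-2-(propanoyloxy)hex-5-enoate | COC(=O)[C@@H](C[C@@H](C)C=C)OC(=O)CC
F6 | step 5 | (5R)-4-methoxy-3-methyl-5-[(2R)-2-methylbut-3-en-1-yl]furan-2(5H)-one | CC1=C(OC)[C@@H](C[C@@H](C)C=C)OC1=O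
F7 | step 5 | (5R)-4-methoxy-3-methyl-5-[(2R,3E)-2-methyl-4-(4,4,5,5-tetramethyl-1,3,2-dioxaborolan-2-yl)but-3-en-1-yl]furan-2(5H)-one | CC1=C(OC)[C@@H](C[C@@H](C)/C=C/B2OC(C)(C)C(C)(C)O2)OC1=O
F8 | step 5 | (5R)-5-[(2R,3E,5E,10R)-13-(furan-3-yl)-2,6,10-trimethyltrideca-3,5-dien-1-yl]-4-methoxy-3-methylfuran-2(5H)-one | CC1=C(OC)[C@@H](C[C@@H](C)/C=C/C=C(\C)CCC[C@@H](C)CCCc2ccoc2)OC1=O
F9 | step 7 | (4R)-6-bromo-4-methylhexan-1-ol | OCCC[C@@H](C)CCBr
F10 | step 7 | {[(4R)-6-bromo-4-methylhexyl]oxy}(tert-butyl)dimethylsilane | CC(C)(C)[Si](C)(C)OCCC[C@@H](C)CCBr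
F11 | step 7 | {(3R)-6-[(tert-butyldimethylsilyl)oxy]-3-methylhexyl}magnesium bromide | CC(C)(C)[Si](C)(C)OCCC[C@@H](C)CC[Mg]Br
F12 | step 7 | tert-butyl{[(4S)-7-(furan-3-yl)-4-methylheptyl]oxy}dimethylsilane | CC(C)(C)[Si](C)(C)OCCC[C@@H](C)CCCc1ccoc1
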